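**Retrosynthetic overview**

1. Forward numbering used throughout: 1 → [2] → 3; 3 + 4 → [5] → 6; 6 + 7 → [8, 9] → 10. Target 10 is (1S,2S,6S): the aroyl group on C1 is trans to both the C2 prenyl and the C6 phenyl group.
2. Key disconnection 10 ⇒ 6 + 7: retro-[4+2] across C1–C2 and C5–C6 of the cyclohexene, the chalcone (pashanone) plus (E)-β-ocimene union presumed in the plant. It is run on the unprotected chalcone as a chiral spiroborate, so one step sets C1, C2 and C6. The trans,trans pattern needs the less usual aroyl-exo (phenyl-endo) mode.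
3. 6 ⇒ 3 + 4: retro-aldol (Claisen–Schmidt) at the enone C=C.
4. 3 ⇒ 1: the second ortho-OH is traced back to a methyl ether ortho to the ketone, removed under chelation control.
5. Ring order: both benzene rings are bought; the cyclohexene is the only ring formed, in the last step.

Assumption: ketone 1 is taken as a catalogue compound (it is also one Friedel–Crafts acetylation away from 3,4,5-trimethoxyphenol); 4 and technical ocimene (E/Z mixture, the source of 7) are bulk chemicals.

Assumption: the VAPOL borate is used as the enantiomer that delivers the drawn series; the facial sense is checked in the first run.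

**Route**

Step 1
Reactants: 1 6'-hydroxy-2',3',4'-trimethoxyacetophenone
Product: 3 2',6'-dihydroxy-3',4'-dimethoxyacetophenone, via aluminium phenolate 2 (not isolated)
Conditions: AlCl3 (3 equiv), PhCl, 80 °C, 1–2 h (monitored); then ice, 2 M HCl
Reagents that add atoms: none
Why: Chelation-directed Lewis-acid O-demethylation (aryl methyl ether cleavage): aluminium held on the ketone oxygen activates only the ortho 2'-OMe for chloride attack at methyl, the 3'- and 4'-OMe groups lack that assistance, and the 6'-O–AlCl2 group has no neighbouring methoxy group to labilise, so the reaction stops after one methyl is lost.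

Step 2
Reactants: 3 2',6'-dihydroxy-3',4'-dimethoxyacetophenone; 4 benzaldehyde
Product: 6 pashanone [(E)-2',6'-dihydroxy-3',4'-dimethoxychalcone], via aldol adduct 5 (not isolated)
Conditions: 4 (1.3 equiv), 50% aq KOH (10 equiv), EtOH, 0 °C → rt, 48 h, N2; then ice, 2 M HCl to pH 4 at 0 °C
Reagents that add atoms: none
Why: Claisen–Schmidt (crossed aldol) condensation: the potassium enolate of the methyl ketone adds to non-enolisable benzaldehyde and E1cB dehydration of aldol 5 gives the conjugated enone as the thermodynamic E isomer, the strongly basic medium holding the product as its open-chain phenolate instead of the flavanone.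

Step 3
Reactants: 6 pashanone; 7 (E)-β-ocimene
Product: 10 (2,6-dihydroxy-3,4-dimethoxyphenyl)[(1S,2S,6S)-3-methyl-2-(3-methylbut-2-en-1-yl)-6-phenylcyclohex-3-en-1-yl]methanone, via chalcone spiroborate 8 (not isolated), via cycloadduct spiroborate 9 (not isolated)
Conditions: VAPOL, BH3·THF, AcOH (1.2 equiv each; VAPOL as whichever enantiomer gives the 1S,2S,6S adduct), THF, rt, 1 h; add 6, 40 °C, 1 h, evaporate; 7 (5 equiv, as technical E/Z ocimene), PhCF3, 4 Å MS, rt, 24–48 h; then MeOH, H2O; SiO2 (ligand recovered)
Reagents that add atoms: none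
Why: Proposed new method: the closest known reaction type is the chiral diol–boron-promoted asymmetric Diels–Alder reaction of 2'-hydroxychalcones with acyclic dienes (spiroborate chelation of phenolate O and C=O locks the enone s-cis and lowers its LUMO, the unsubstituted diene terminus bonds to the β-carbon), which with (E)-β-ocimene normally gives the aroyl-endo adduct, whereas here the E-enone fixes C1/C6 trans, the chosen ligand enantiomer is expected to cover the Cα-Re/Cβ-Re face so that bonding on the Si/Si face gives 1S and 6S, and the phenanthrene vault of VAPOL that overhangs the boron chelate is expected to clash with the 3-methyl group that an aroyl-endo approach must place over that chelate, diverting the diene to the aroyl-exo (phenyl-endo) transition state that puts the prenyl group trans to the aroyl group (2S).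

**Compound list**

1 | 6'-hydroxy-2',3',4'-trimethoxyacetophenone, 1-(6-hydroxy-2,3,4-trimethoxyphenyl)ethan-1-one | CC(=O)c1c(O)cc(OC)c(OC)c1OC | starting material
2 | bis(dichloroaluminium) 2',6'-diphenolate of 3, ArO–AlCl2 at both phenol oxygens | CC(=O)c1c(O[Al](Cl)Cl)cc(OC)c(OC)c1O[Al](Cl)Cl | intermediate (not isolated)
3 | 2',6'-dihydroxy-3',4'-dimethoxyacetophenone, 1-(2,6-dihydroxy-3,4-dimethoxyphenyl)ethan-1-one | CC(=O)c1c(O)cc(OC)c(OC)c1O | intermediate
4 | benzaldehyde | O=Cc1ccccc1 | starting material
5 | aldol adduct, racemic 1-(2,6-dihydroxy-3,4-dimethoxyphenyl)-3-hydroxy-3-phenylpropan-1-one (present as its potassium salt) | COc1cc(O)c(C(=O)CC(O)c2ccccc2)c(O)c1OC | intermediate (not isolated)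
6 | pashanone, (E)-1-(2,6-dihydroxy-3,4-dimethoxyphenyl)-3-phenylprop-2-en-1-one | COc1cc(O)c(C(=O)/C=C/c2ccccc2)c(O)c1OC | intermediate
7 | (E)-β-ocimene, (3E)-3,7-dimethylocta-1,3,6-triene | C=C/C(C)=C/CC=C(C)C | starting material
8 | chalcone spiroborate B[VAPOL diolate][6 bound through the 6'-phenolate O and the C=O]; the 2'-O-bound isomer is equivalent; the hand of the biaryl axis cannot be written in SMILES | COc1cc2c(c(O)c1OC)C(/C=C/c1ccccc1)=[O+][B-]3(O2)Oc2c4c5ccccc5ccc4cc(-c4ccccc4)c2-c2c(-c4ccccc4)cc4ccc5ccccc5c4c2O3 | intermediate (not isolated)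
9 | cycloadduct spiroborate B[VAPOL diolate][10 bound through the 6'-phenolate O and the C=O], cyclohexene (1S,2S,6S) | COc1cc2c(c(O)c1OC)C([C@H]1[C@H](CC=C(C)C)C(C)=CC[C@@H]1c1ccccc1)=[O+][B-]3(O2)Oc2c4c5ccccc5ccc4cc(-c4ccccc4)c2-c2c(-c4ccccc4)cc4ccc5ccccc5c4c2O3 | intermediate (not isolated)
10 | (2,6-dihydroxy-3,4-dimethoxyphenyl)[(1S,2S,6S)-3-methyl-2-(3-methylbut-2-en-1-yl)-6-phenylcyclohex-3-en-1-yl]methanone | COc1cc(O)c(C(=O)[C@H]2[C@H](CC=C(C)C)C(C)=CC[C@@H]2c2ccccc2)c(O)c1OC | target

**Totals**

Total step count: 3. Longest linear sequence: 3 steps (1 → 3 → 6 → 10); 4 and 7 enter as single convergent inputs.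

**Steps most likely to fail, with fallbacks**

Step 3 (highest risk). The aroyl-exo preference is a ligand-based prediction against the usual endo outcome, so the main product may be the cis,trans 2-epimer. The free second phenol may also add to the activated enone to give a flavanone. The fallback sets out from 6 and comes back at 10. Ac2O, pyridine and DMAP give 2',6'-diacetoxy-3',4'-dimethoxychalcone F1, whose twisted, non-chelating aroyl group has a weaker endo preference. F1 is heated with 7 without any Lewis acid (neat, 150 °C, sealed tube, or 19 kbar, CH2Cl2, rt). The racemic trans,trans cycloadduct diacetate F2 is expected to be the minor diastereomer and is separated from the endo isomer and the regioisomer by preparative HPLC. K2CO3 in MeOH cleaves the acetates to the racemic target F3, and F3 is resolved on a chiral stationary phase (supercritical-fluid chromatography) to give 10.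

Step 1. The carbonyl is already chelated by the 6'-O–Al group, so cleavage of the 2'-OMe needs forcing conditions and may spill over to the 3'-OMe. The fallback sets out from 1 and comes back at 6, bypassing 3. Claisen–Schmidt condensation of 1 with 4 (KOH, EtOH) gives 2'-hydroxy-4',5',6'-trimethoxychalcone F4. NaOAc in refluxing EtOH closes it (oxa-Michael) to racemic 5,6,7-trimethoxyflavanone F5. With no phenol competing for the carbonyl, AlCl3 in MeCN at 60 °C removes only the peri 5-OMe to give racemic 5-hydroxy-6,7-dimethoxyflavanone F6. 50% aq KOH in EtOH at rt opens the pyranone ring (retro-oxa-Michael), and cold acidification delivers 6.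

Step 2. The diphenolate lowers the acidity of the methyl ketone, and the product can close to the flavanone on acidification. The fallback sets out from 3 and comes back at 6. NaH and MOMCl in DMF give 2',6'-bis(methoxymethoxy)-3',4'-dimethoxyacetophenone F7. Condensation with 4 (KOH, EtOH, rt) then proceeds on a neutral ketone with no cyclisation path and gives 2',6'-bis(methoxymethoxy)-3',4'-dimethoxychalcone F8. 3 M HCl in MeOH at 40 °C removes both acetals to give 6.

**Further compounds**

F1 | step 3 | 2',6'-diacetoxy-3',4'-dimethoxychalcone | COc1cc(OC(C)=O)c(C(=O)/C=C/c2ccccc2)c(OC(C)=O)c1OC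
F2 | step 3 | racemic trans,trans cycloadduct diacetate, 1:1 mixture of the (1S,2S,6S) and (1R,2R,6R) forms | COc1cc(OC(C)=O)c(C(=O)[C@H]2[C@H](CC=C(C)C)C(C)=CC[C@@H]2c2ccccc2)c(OC(C)=O)c1OC.COc1cc(OC(C)=O)c(C(=O)[C@@H]2[C@@H](CC=C(C)C)C(C)=CC[C@H]2c2ccccc2)c(OC(C)=O)c1OC
F3 | step 3 | racemic target, 1:1 mixture of 10 and its (1R,2R,6R) mirror image | COc1cc(O)c(C(=O)[C@H]2[C@H](CC=C(C)C)C(C)=CC[C@@H]2c2ccccc2)c(O)c1OC.COc1cc(O)c(C(=O)[C@@H]2[C@@H](CC=C(C)C)C(C)=CC[C@H]2c2ccccc2)c(O)c1OC
F4 | step 1 | 2'-hydroxy-4',5',6'-trimethoxychalcone, (E) | COc1cc(O)c(C(=O)/C=C/c2ccccc2)c(OC)c1OC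
F5 | step 1 | racemic 5,6,7-trimethoxyflavanone | COc1cc2OC(c3ccccc3)CC(=O)c2c(OC)c1OC
F6 | step 1 | racemic 5-hydroxy-6,7-dimethoxyflavanone | COc1cc2OC(c3ccccc3)CC(=O)c2c(O)c1OC
F7 | step 2 | 2',6'-bis(methoxymethoxy)-3',4'-dimethoxyacetophenone | CC(=O)c1c(OCOC)cc(OC)c(OC)c1OCOC
F8 | step 2 | 2',6'-bis(methoxymethoxy)-3',4'-dimethoxychalcone, (E) | COCOc1cc(OC)c(OC)c(OCOC)c1C(=O)/C=C/c1ccccc1
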